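**Plan**
- Retrosynthesis: first cut the ArCH2–C6' bond of the methylene bridge, giving chromene ketone 15, trione 23 and a one-carbon unit. Then cut O1–C8a and C4–C4a of the 2H-chromene (aryne 11 + 3-methylbut-2-enal 10). Then cut C2–C3 and C5–C6 of the cyclohexadienone ring (malonate half-ester 19 + pentane-2,4-dione 20).
- Enabling feature: C4a and C8a are adjacent carbons of the benzene ring, so both ring-fusion bonds of the pyran ring can be made on a 1,2-didehydroarene. The oxygen on C5, next to C4a, polarises that aryne so that the aldehyde O goes to C8a (next to the butanoyl-bearing C8) and the aldehyde C to C4a. This fixes the 8-acyl-5,7-dioxygenated pattern.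
- Forward, fragment 1: phloroglucinol → silyl triflate 9 by a one-flask double directed ortho-metalation (silylation, then acylation) → aryne cascade closes the pyran ring (step 5) → deprotection to 15.
- Forward, fragment 2: malonate alkylation → esterase desymmetrisation → dianion acylation → Dieckmann closure of the carbocycle (23). The CH2 bridge joins both halves last (Mannich base / ortho-quinone methide).
- Stereochemistry: the single quaternary centre comes from enzymatic desymmetrisation of prochiral diester 18. The acid arm becomes C5 and the ester arm C3, so (R)-19 → (4R)-23 → target. The centre has no enolisable H and cannot epimerise later.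

Key step: step 5

Assumption: pig liver esterase is taken to hydrolyse the pro-S ester group of 18, the sense expected for a long lipophilic substituent next to methyl; enol tautomers of 22, 23 and 26 are drawn as in the target.

**Step 1**
Reactants: 1 benzene-1,3,5-triol (phloroglucinol)
Product: 2 3,5-bis(methoxymethoxy)phenol
Conditions: NaH (2.0 equiv), MOMCl (2.0 equiv), DMF, 0 °C; chromatography
Reagents that add atoms: chloromethyl methyl ether, COCCl
Why: Williamson O-alkylation of the phenoxide is run statistically to the bis-ether, which should be separable from the recyclable mono- and tris-ethers, and its mirror symmetry makes the two positions ortho to the free OH equivalent for step 3.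

**Step 2**
Reactants: 2 3,5-bis(methoxymethoxy)phenol
Product: 3 3,5-bis(methoxymethoxy)phenyl propan-2-ylcarbamate
Conditions: i-PrNCO (1.2 equiv), Et3N (0.2 equiv), CH2Cl2, rt
Reagents that add atoms: 2-isocyanatopropane, CC(C)N=C=O
Why: Amine-catalysed addition of the phenol to the isocyanate (O-carbamoylation) installs a secondary aryl carbamate that is a strong director for ortho-metalation and can later be removed under mild E1cB conditions that a ketone tolerates.

**Step 3**
Reactants: 3 3,5-bis(methoxymethoxy)phenyl propan-2-ylcarbamate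
Product: 7 2-butanoyl-3,5-bis(methoxymethoxy)-6-(trimethylsilyl)phenyl propan-2-ylcarbamate, via N-silyl carbamate 4 (not isolated), via N-silyl arylsilane 5 (not isolated), via N-silyl aryl ketone 6 (not isolated)
Conditions: TBSOTf (1.1 equiv), TMEDA, Et2O, 0 °C to rt; n-BuLi (2.1 equiv), TMEDA, −78 °C; TMSCl (1.05 equiv), −78 to −20 °C; n-BuLi (1.3 equiv), −78 °C; N-methoxy-N-methylbutanamide (1.6 equiv), −78 to 0 °C; aq. NaHSO4 work-up
Reagents that add atoms: chlorotrimethylsilane, C[Si](C)(C)Cl; N-methoxy-N-methylbutanamide, CCCC(=O)N(C)OC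
Why: Iterative directed ortho-metalation in one flask: after in situ N-silylation (4; one equivalent of the first n-BuLi charge neutralises the TMEDA·HOTf formed) the carbamate directs lithiation to a carbon flanked by carbamate and OMOM rather than to the carbon between the two weaker OMOM directors, C-silylation gives 5 with the N–Si bond still in place, a second lithiation at the one remaining carbamate/OMOM-flanked carbon and acylation with the N-methoxy-N-methylamide (chelated tetrahedral adduct, no over-addition) give 6 on quenching, and the acidic work-up hydrolyses the N–Si bond to 7.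

**Step 4**
Reactants: 7 2-butanoyl-3,5-bis(methoxymethoxy)-6-(trimethylsilyl)phenyl propan-2-ylcarbamate
Product: 9 2-butanoyl-3,5-bis(methoxymethoxy)-6-(trimethylsilyl)phenyl trifluoromethanesulfonate, via silylphenol 8 (not isolated)
Conditions: DBU, Et2NH, MeCN, 40 °C; then PhNTf2, rt
Reagents that add atoms: 1,1,1-trifluoro-N-phenyl-N-[(trifluoromethyl)sulfonyl]methanesulfonamide, O=S(=O)(N(c1ccccc1)S(=O)(=O)C(F)(F)F)C(F)(F)F
Why: Base-induced E1cB fragmentation of the secondary carbamate (isopropyl isocyanate trapped by Et2NH as the urea) gives phenoxide 8, which is O-sulfonylated in the same flask to the ortho-silylaryl triflate; the ketone, MOM and C–Si groups should be inert to DBU.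

**Step 5**
Reactants: 9 2-butanoyl-3,5-bis(methoxymethoxy)-6-(trimethylsilyl)phenyl trifluoromethanesulfonate; 10 3-methylbut-2-enal
Product: 14 1-[5,7-bis(methoxymethoxy)-2,2-dimethyl-2H-chromen-8-yl]butan-1-one, via aryne 11 (not isolated), via benzoxete 12 (not isolated), via ortho-quinone methide 13 (not isolated)
Conditions: CsF (3 equiv), 10 (4 equiv), MeCN, 25 to 50 °C, slow addition of 9
Reagents that add atoms: none
Why: Fluoride attacks silicon of 9 and triflate leaves to give aryne 11; the carbonyl oxygen of 10 adds to the aryne carbon remote from the adjacent OMOM group (the former triflate carbon, future C8a), and the aryl anion formed next to OMOM closes on the carbonyl carbon (future C4) to give 2H-benzoxete 12 in a stepwise formal [2+2] cycloaddition. Thermal 4π-electrocyclic opening of 12 gives ortho-quinone methide 13, whose Z-dienone closes the pyran ring by disrotatory oxa-6π-electrocyclisation onto the CMe2 terminus, forming O1–C2 and restoring aromaticity. The closest known reaction type is the 2H-chromene synthesis from arynes and α,β-unsaturated aldehydes, read with the regioselectivity model for 3-alkoxyarynes. No stereocentre is formed. The step needs regioselectivity (O to C8a, C to C4a), which the inductive polarisation by the oxygen next to the aryne should secure over the weaker, twisted butanoyl group; it also needs chemoselectivity for the aldehyde over the hindered ketone and [2+2] over [4+2], the latter being disfavoured by the β,β-dimethyl terminus of 10.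

**Step 6**
Reactants: 14 1-[5,7-bis(methoxymethoxy)-2,2-dimethyl-2H-chromen-8-yl]butan-1-one
Product: 15 1-(5,7-dihydroxy-2,2-dimethyl-2H-chromen-8-yl)butan-1-one
Conditions: 3 M aq. HCl, MeOH, 45 °C
Reagents that add atoms: none
Why: Acid-catalysed transacetalisation of the two MOM ethers with methanol frees both phenols, and dilute HCl in methanol should leave the acyl-deactivated chromene double bond alone.

**Step 7**
Reactants: 16 dimethyl 2-methylpropanedioate; 17 (2E)-1-bromo-3,7-dimethylocta-2,6-diene (geranyl bromide)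
Product: 18 dimethyl 2-[(2E)-3,7-dimethylocta-2,6-dien-1-yl]-2-methylpropanedioate
Conditions: NaH (1.1 equiv), THF, 0 °C to rt
Reagents that add atoms: none
Why: Malonate alkylation (SN2) of the sodium enolate with the primary allylic bromide gives the prochiral quaternary diester with the 2E geometry unchanged.

**Step 8**
Reactants: 18 dimethyl 2-[(2E)-3,7-dimethylocta-2,6-dien-1-yl]-2-methylpropanedioate
Product: 19 (2R,4E)-2-(methoxycarbonyl)-2,5,9-trimethyldeca-4,8-dienoic acid
Conditions: pig liver esterase, phosphate buffer pH 7.5, DMSO (10% v/v), 25 °C, pH-stat with 1 M NaOH; then HCl to pH 2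
Reagents that add atoms: water, O
Why: Enzymatic desymmetrisation (enantiotopic-group-selective ester hydrolysis): the esterase hydrolyses one of the two enantiotopic CO2Me groups of 18 (the pro-S one by assumption), which sets the quaternary stereocentre as R, and stops at the mono-acid because the carboxylate is not accepted as a substrate.

**Step 9**
Reactants: 19 (2R,4E)-2-(methoxycarbonyl)-2,5,9-trimethyldeca-4,8-dienoic acid; 20 pentane-2,4-dione
Product: 22 methyl (2R,4E)-2-(3,5-dioxohexanoyl)-2,5,9-trimethyldeca-4,8-dienoate, via acid chloride 21 (not isolated)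
Conditions: 1-chloro-N,N,2-trimethylprop-1-en-1-amine (1.2 equiv), CH2Cl2, 0 °C to rt, evaporate; then add at −78 °C to the dianion of 20 (3 equiv, from LiN(i-Pr)2, 6 equiv, THF, −78 to 0 °C); cold 1 M HCl work-up
Reagents that add atoms: none
Why: Neutral conversion of the acid into acid chloride 21 (no α-H, so no ketene and no racemisation) followed by Claisen-type C-acylation of the 1,3-diketone dianion at its terminal carbanion attaches the acid-derived carbonyl, the future C5, while the far less electrophilic neopentyl-type methyl ester, the future C3, is untouched.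

**Step 10**
Reactants: 22 methyl (2R,4E)-2-(3,5-dioxohexanoyl)-2,5,9-trimethyldeca-4,8-dienoate
Product: 23 (4R)-2-acetyl-4-[(2E)-3,7-dimethylocta-2,6-dien-1-yl]-3,5-dihydroxy-4-methylcyclohexa-2,5-dien-1-one
Conditions: KOt-Bu (3 equiv), THF, 0 °C to rt; 1 M HCl work-up
Reagents that add atoms: none
Why: Dieckmann (intramolecular Claisen) condensation: in the dianion of 22 the doubly activated carbon between the acetyl and the neighbouring ketone attacks the methyl ester in the only geometrically possible closure (6-exo-trig), the delocalised triketonate drives it forward, and the quaternary centre keeps its configuration because it has no enolisable H.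

**Step 11**
Reactants: 15 1-(5,7-dihydroxy-2,2-dimethyl-2H-chromen-8-yl)butan-1-one; 23 (4R)-2-acetyl-4-[(2E)-3,7-dimethylocta-2,6-dien-1-yl]-3,5-dihydroxy-4-methylcyclohexa-2,5-dien-1-one
Product: 26 (4R)-2-acetyl-6-[(8-butanoyl-5,7-dihydroxy-2,2-dimethyl-2H-chromen-6-yl)methyl]-4-[(2E)-3,7-dimethylocta-2,6-dien-1-yl]-3,5-dihydroxy-4-methylcyclohexa-2,5-dien-1-one, via Mannich base 24 (not isolated), via ortho-quinone methide 25 (not isolated)
Conditions: CH2(NMe2)2 (1.05 equiv), 1,4-dioxane, 40 °C, volatiles removed; then 23 (1.1 equiv), 1,4-dioxane, 90 °C, N2 stream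
Reagents that add atoms: N,N,N',N'-tetramethylmethanediamine, CN(C)CN(C)C
Why: A phenolic Mannich reaction at the only free arene CH of 15 gives 24, which on heating with the vinylogous acid 23 loses Me2NH to ortho-quinone methide 25, and Michael addition of the enol carbon C6 of 23 (its only unsubstituted nucleophilic carbon) builds the CH2 bridge without touching the stereocentre.

**Compound list**
1 | benzene-1,3,5-triol (phloroglucinol) | Oc1cc(O)cc(O)c1 | starting material
2 | 3,5-bis(methoxymethoxy)phenol | COCOc1cc(O)cc(OCOC)c1 | intermediate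
3 | 3,5-bis(methoxymethoxy)phenyl propan-2-ylcarbamate | CC(C)NC(=O)Oc1cc(OCOC)cc(OCOC)c1 | intermediate
4 | 3,5-bis(methoxymethoxy)phenyl [tert-butyl(dimethyl)silyl](propan-2-yl)carbamate | CC(C)N([Si](C)(C)C(C)(C)C)C(=O)Oc1cc(OCOC)cc(OCOC)c1 | intermediate
5 | 3,5-bis(methoxymethoxy)-2-(trimethylsilyl)phenyl [tert-butyl(dimethyl)silyl](propan-2-yl)carbamate | CC(C)N([Si](C)(C)C(C)(C)C)C(=O)Oc1cc(OCOC)cc(OCOC)c1[Si](C)(C)C | intermediate
6 | 2-butanoyl-3,5-bis(methoxymethoxy)-6-(trimethylsilyl)phenyl [tert-butyl(dimethyl)silyl](propan-2-yl)carbamate | CCCC(=O)c1c(OCOC)cc(OCOC)c([Si](C)(C)C)c1OC(=O)N(C(C)C)[Si](C)(C)C(C)(C)C | intermediate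
7 | 2-butanoyl-3,5-bis(methoxymethoxy)-6-(trimethylsilyl)phenyl propan-2-ylcarbamate | CCCC(=O)c1c(OCOC)cc(OCOC)c([Si](C)(C)C)c1OC(=O)NC(C)C | intermediate
8 | 1-[2-hydroxy-4,6-bis(methoxymethoxy)-3-(trimethylsilyl)phenyl]butan-1-one | CCCC(=O)c1c(OCOC)cc(OCOC)c([Si](C)(C)C)c1O | intermediate
9 | 2-butanoyl-3,5-bis(methoxymethoxy)-6-(trimethylsilyl)phenyl trifluoromethanesulfonate | CCCC(=O)c1c(OCOC)cc(OCOC)c([Si](C)(C)C)c1OS(=O)(=O)C(F)(F)F | intermediate
10 | 3-methylbut-2-enal | CC(C)=CC=O | starting material
11 | 1-[2,3-didehydro-4,6-bis(methoxymethoxy)phenyl]butan-1-one (aryne) | CCCC(=O)C1=C(OCOC)C=C(OCOC)C#C1 | intermediate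
12 | 1-[3,5-bis(methoxymethoxy)-2-(2-methylprop-1-en-1-yl)-2H-1-benzoxet-6-yl]butan-1-one (racemic) | CCCC(=O)c1c(OCOC)cc(OCOC)c2c1OC2C=C(C)C | intermediate
13 | (6Z)-2-butanoyl-3,5-bis(methoxymethoxy)-6-(3-methylbut-2-en-1-ylidene)cyclohexa-2,4-dien-1-one | CCCC(=O)C1=C(OCOC)C=C(OCOC)/C(=C/C=C(C)C)C1=O | intermediate
14 | 1-[5,7-bis(methoxymethoxy)-2,2-dimethyl-2H-chromen-8-yl]butan-1-one | CCCC(=O)c1c(OCOC)cc(OCOC)c2C=CC(C)(C)Oc12 | intermediate
15 | 1-(5,7-dihydroxy-2,2-dimethyl-2H-chromen-8-yl)butan-1-one | CCCC(=O)c1c(O)cc(O)c2C=CC(C)(C)Oc12 | intermediate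
16 | dimethyl 2-methylpropanedioate | COC(=O)C(C)C(=O)OC | starting material
17 | (2E)-1-bromo-3,7-dimethylocta-2,6-diene (geranyl bromide) | CC(C)=CCC/C(C)=C/CBr | starting material
18 | dimethyl 2-[(2E)-3,7-dimethylocta-2,6-dien-1-yl]-2-methylpropanedioate | COC(=O)C(C)(C/C=C(\C)CCC=C(C)C)C(=O)OC | intermediate
19 | (2R,4E)-2-(methoxycarbonyl)-2,5,9-trimethyldeca-4,8-dienoic acid | OC(=O)[C@@](C)(C/C=C(\C)CCC=C(C)C)C(=O)OC | intermediate
20 | pentane-2,4-dione | CC(=O)CC(C)=O | starting material
21 | methyl (2S,4E)-2-(chlorocarbonyl)-2,5,9-trimethyldeca-4,8-dienoate | ClC(=O)[C@@](C)(C/C=C(\C)CCC=C(C)C)C(=O)OC | intermediate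
22 | methyl (2R,4E)-2-(3,5-dioxohexanoyl)-2,5,9-trimethyldeca-4,8-dienoate | CC(=O)CC(=O)CC(=O)[C@@](C)(C/C=C(\C)CCC=C(C)C)C(=O)OC | intermediate
23 | (4R)-2-acetyl-4-[(2E)-3,7-dimethylocta-2,6-dien-1-yl]-3,5-dihydroxy-4-methylcyclohexa-2,5-dien-1-one | O=C1C=C(O)[C@@](C)(C/C=C(\C)CCC=C(C)C)C(O)=C1C(C)=O | intermediate
24 | 1-{6-[(dimethylamino)methyl]-5,7-dihydroxy-2,2-dimethyl-2H-chromen-8-yl}butan-1-one | CCCC(=O)c1c(O)c(CN(C)C)c(O)c2C=CC(C)(C)Oc12 | intermediate
25 | 8-butanoyl-5-hydroxy-2,2-dimethyl-6-methylidene-2H-chromen-7(6H)-one | CCCC(=O)C1=C2OC(C)(C)C=CC2=C(O)C(=C)C1=O | intermediate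
26 | (4R)-2-acetyl-6-[(8-butanoyl-5,7-dihydroxy-2,2-dimethyl-2H-chromen-6-yl)methyl]-4-[(2E)-3,7-dimethylocta-2,6-dien-1-yl]-3,5-dihydroxy-4-methylcyclohexa-2,5-dien-1-one | CCCC(=O)c1c(O)c(CC2=C(O)[C@@](C)(C/C=C(\C)CCC=C(C)C)C(O)=C(C(C)=O)C2=O)c(O)c2c1OC(C)(C)C=C2 | target

**Step count and risks**
Total steps: 11. Longest linear sequence: 7 (steps 1–6, then 11); the second branch is steps 7–10.

Most likely to fail:

1. Step 5. The aldehyde may add to the unsymmetrical, ketone-flanked aryne with poor regiocontrol, or the aryne may be diverted (fluoride-induced self-condensation of the enal, or capture of the ortho-quinone methide by a second aryne). The fallback sets out from 3 and comes back to the route at 14, replacing the aryne by an aromatic propargyl Claisen cascade. A single directed ortho-metalation of 3 (TBSOTf/TMEDA, then n-BuLi/TMEDA, then N-methoxy-N-methylbutanamide, aq. NaHSO4 work-up), with the C-silylation left out, would give 2-butanoyl-3,5-bis(methoxymethoxy)phenyl propan-2-ylcarbamate F1. DBU/Et2NH in MeCN would then free 1-[2-hydroxy-4,6-bis(methoxymethoxy)phenyl]butan-1-one F2. O-Alkylation with 3-chloro-3-methylbut-1-yne (K2CO3, KI, CuI cat., acetone, reflux) would give 1-[2,4-bis(methoxymethoxy)-6-(2-methylbut-3-yn-2-yloxy)phenyl]butan-1-one F3. Heating F3 in xylene at 140 °C would take it through aromatic propargyl Claisen rearrangement, [1,5]-H shift and oxa-6π-electrocyclisation to 14; only one ortho position of the ether is free, so the regiochemistry is fixed.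

2. Step 9. Proton transfer from the acidic triketone product may quench the dianion, and O-acylation or double acylation may compete. The fallback sets out from 19 and comes back to the route at 22, using an isoxazole as a masked 1,3-diketone. Compound 19 is converted into 21 as in step 9 and added to 5-(lithiomethyl)-3-methyl-1,2-oxazole (from 3,5-dimethyl-1,2-oxazole, n-BuLi, THF, −78 °C) to give methyl (2R,4E)-2,5,9-trimethyl-2-[(3-methyl-1,2-oxazol-5-yl)acetyl]deca-4,8-dienoate F4. Reductive N–O cleavage with Mo(CO)6 in MeCN/H2O at 80 °C would give methyl (2R,4E)-2-[(4Z)-5-amino-3-oxohex-4-enoyl]-2,5,9-trimethyldeca-4,8-dienoate F5, and hydrolysis of this vinylogous amide with 1 M HCl in THF would give 22.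

3. Step 8. The esterase may discriminate the enantiotopic ester groups poorly, or with the opposite sense, on this lipophilic substrate. The fallback sets out from 18 and comes back to the route at 19 by classical resolution. Mono-saponification of 18 (KOH, 1.0 equiv, MeOH/H2O) would give racemic 2-(methoxycarbonyl)-2,5,9-trimethyldeca-4,8-dienoic acid F6. Fractional crystallisation with 1-phenylethan-1-amine (whichever enantiomer gives the less soluble salt of the R acid) would give 1-phenylethan-1-aminium (2R,4E)-2-(methoxycarbonyl)-2,5,9-trimethyldeca-4,8-dienoate F7, and acidification of F7 would give 19.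

**Further compounds**
F1 | step 5 | 2-butanoyl-3,5-bis(methoxymethoxy)phenyl propan-2-ylcarbamate | CCCC(=O)c1c(OCOC)cc(OCOC)cc1OC(=O)NC(C)C
F2 | step 5 | 1-[2-hydroxy-4,6-bis(methoxymethoxy)phenyl]butan-1-one | CCCC(=O)c1c(OCOC)cc(OCOC)cc1O
F3 | step 5 | 1-[2,4-bis(methoxymethoxy)-6-(2-methylbut-3-yn-2-yloxy)phenyl]butan-1-one | CCCC(=O)c1c(OCOC)cc(OCOC)cc1OC(C)(C)C#C
F4 | step 9 | methyl (2R,4E)-2,5,9-trimethyl-2-[(3-methyl-1,2-oxazol-5-yl)acetyl]deca-4,8-dienoate | Cc1cc(CC(=O)[C@@](C)(C/C=C(\C)CCC=C(C)C)C(=O)OC)on1
F5 | step 9 | methyl (2R,4E)-2-[(4Z)-5-amino-3-oxohex-4-enoyl]-2,5,9-trimethyldeca-4,8-dienoate | C/C(N)=C/C(=O)CC(=O)[C@@](C)(C/C=C(\C)CCC=C(C)C)C(=O)OC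
F6 | step 8 | racemic 2-(methoxycarbonyl)-2,5,9-trimethyldeca-4,8-dienoic acid (4E) | OC(=O)C(C)(C/C=C(\C)CCC=C(C)C)C(=O)OC
F7 | step 8 | 1-phenylethan-1-aminium (2R,4E)-2-(methoxycarbonyl)-2,5,9-trimethyldeca-4,8-dienoate (one enantiomer of the amine, its stereocentre left unspecified in the SMILES) | CC([NH3+])c1ccccc1.[O-]C(=O)[C@@](C)(C/C=C(\C)CCC=C(C)C)C(=O)OC
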